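Retrosynthesis cuts ring C of the upper unit at C3–C4 and O1–C2 (one cycloaddition), then the bond between the future C4 and C8' of the lower unit (aryllithium plus aldehyde), and in the two-carbon partner the enol C–O bond and the styryl C=C bond.
Enabling feature: O1 and C4 are ortho substituents of benzo ring A, so O1–C8a–C4a–C4 is a masked o-quinone methide whose methide carbon C4 already carries ring D through C8'. C2 (with aryl ring B) and C3 (with its oxygen) are the two carbons of a trans β-oxygenated styrene, and the all-trans C2/C3/C4 triad is the endo adduct of these two (E)-configured partners.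
Forward order: rings D, E and F come intact from (-)-epiafzelechin (benzylated, brominated at C8'); ring A is attached through a carbinol carbon; ring C is closed last; the ester and the benzyl ethers are then removed.
Stereochemistry: C2' and C3' are bought with epiafzelechin; the relative configuration at C2, C3 and C4 follows from the (E)-alkene and the endo transition state; the absolute sense comes from a chiral phosphoric acid.

Key step: step 10

Remark on the chemistry: (-)-epiafzelechin (2R,3R) is taken as the purchasable natural product; the carbinol centre made at the fragment union is carried as both epimers because the key step flattens it; the phosphoric acid enantiomer that gives 15 is chosen by trial.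

Step 1
Reactants: 1 (-)-epiafzelechin
Product: 2 5,7,4'-tri-O-benzylepiafzelechin
Conditions: BnBr (3.3 equiv), K2CO3, DMF, 0 °C → rt
Reagents that add atoms: benzyl bromide, BrCc1ccccc1
Why: Williamson etherification in which K2CO3 ionises only the three phenols, so the secondary hydroxyl stays free and the mild base leaves the cis-(2R,3R) centres untouched.

Step 2
Reactants: 2 5,7,4'-tri-O-benzylepiafzelechin
Product: 3 8-bromo-5,7,4'-tri-O-benzylepiafzelechin
Conditions: NBS (1.0 equiv), CH2Cl2, –78 °C → rt
Reagents that add atoms: N-bromosuccinimide, O=C1CCC(=O)N1Br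
Why: Electrophilic aromatic bromination of the phloroglucinol-type ring D, which in 5,7-di-O-benzylflavan-3-ols is known to take place at C8' rather than C6', while the mono-alkoxylated ring E is far less reactive.

Step 3
Reactants: 3 8-bromo-5,7,4'-tri-O-benzylepiafzelechin
Product: 4 8-bromo-3,5,7,4'-tetra-O-benzylepiafzelechin
Conditions: NaH, BnBr, DMF, 0 °C → rt
Reagents that add atoms: benzyl bromide, BrCc1ccccc1
Why: Williamson etherification of the sodium alkoxide; with every phenol already capped no phenolate can open ring F, so C2' and C3' keep their configuration, and the aryl bromide is inert.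

Step 4
Reactants: 5 4-(benzyloxy)-2-hydroxybenzaldehyde
Product: 6 2-(allyloxy)-4-(benzyloxy)benzaldehyde
Conditions: allyl bromide, K2CO3, DMF, rt
Reagents that add atoms: allyl bromide, C=CCBr
Why: Williamson etherification of the salicylaldehyde phenol; allyl is chosen because zerovalent palladium removes it later under neutral conditions that benzyl ethers and an acid-labile benzhydrol tolerate.

Step 5
Reactants: 4 8-bromo-3,5,7,4'-tetra-O-benzylepiafzelechin; 6 2-(allyloxy)-4-(benzyloxy)benzaldehyde
Product: 8 [2-(allyloxy)-4-(benzyloxy)phenyl][(2R,3R)-3,5,7-tris(benzyloxy)-2-(4-benzyloxyphenyl)chroman-8-yl]methanol (both carbinol epimers), via C8' aryllithium 7 (not isolated)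
Conditions: t-BuLi (2.1 equiv), THF, –78 °C; then 6, –78 → –40 °C; pH 7 aqueous quench
Reagents that add atoms: none
Why: Bromine–lithium exchange followed by 1,2-addition of the aryllithium to the aldehyde, the established way to functionalise C8 of perbenzylated 8-bromoflavan-3-ols; the new carbinol centre forms without control and is irrelevant because it becomes sp2 in step 10.

Step 6
Reactants: 8 allyl-protected benzhydrol
Product: 9 [4-(benzyloxy)-2-hydroxyphenyl][(2R,3R)-3,5,7-tris(benzyloxy)-2-(4-benzyloxyphenyl)chroman-8-yl]methanol (both carbinol epimers)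
Conditions: Pd(PPh3)4 (5 mol %), morpholine, THF, rt; filtration through Et3N-deactivated silica
Reagents that add atoms: none
Why: Tsuji–Trost deallylation, in which zerovalent palladium ionises the aryl allyl ether to a π-allyl complex that morpholine intercepts; the medium is neutral to basic, so the benzyl ethers stay and the ionisation-prone benzhydrol meets no acid.

Step 7
Reactants: 10 4-(benzyloxy)benzaldehyde
Product: 11 (E)-2-[4-(benzyloxy)styryl]-4,4,5,5-tetramethyl-1,3,2-dioxaborolane
Conditions: CH2(Bpin)2, lithium 2,2,6,6-tetramethylpiperidide (LiTMP), THF, 0 °C; then 10, –78 °C → rt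
Reagents that add atoms: bis(4,4,5,5-tetramethyl-1,3,2-dioxaborolan-2-yl)methane, CC1(C)OB(CB2OC(C)(C)C(C)(C)O2)OC1(C)C
Why: Boron–Wittig olefination, in which the α-boryl carbanion adds to the aldehyde and a borate is eliminated, a process known to give trans-alkenylboronates from aryl aldehydes.

Step 8
Reactants: 11 (E)-styrylboronic pinacol ester
Product: 12 potassium (E)-[4-(benzyloxy)styryl]trifluoroborate
Conditions: KHF2 (aq), MeOH, rt; pinacol removed by repeated evaporation from aqueous MeOH
Reagents that add atoms: potassium hydrogen difluoride, [K+].[F-].F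
Why: Ligand exchange at boron with KHF2 gives the crystalline trifluoroborate with the alkene geometry unchanged, the form of the boron reagent that is competent in the copper-catalysed C–O coupling.

Step 9
Reactants: 12 potassium (E)-[4-(benzyloxy)styryl]trifluoroborate
Product: 13 (E)-4-(benzyloxy)styryl acetate
Conditions: AcOH, CuBr (10 mol %), DMAP (20 mol %), 4 Å MS, O2 (1 atm), MeCN, 60 °C
Reagents that add atoms: acetic acid, CC(=O)O
Why: Chan–Lam–Evans oxidative coupling of an alkenyltrifluoroborate with a carboxylic acid, which is stereoretentive at the alkene, so the (E)-geometry fixed in step 7 is handed on to the enol acetate without the E/Z mixture that enolisation of an arylacetaldehyde would give.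

Step 10
Reactants: 9 o-hydroxybenzhydrol; 13 (E)-4-(benzyloxy)styryl acetate
Product: 15 hexa-O-benzyl guibourtinidol-(4α→8)-epiafzelechin 3-O-acetate [(2R,3S,4S) upper unit, (2R,3R) lower unit], via (E)-o-quinone methide 14 (not isolated)
Conditions: TRIP [3,3'-bis(2,4,6-triisopropylphenyl)-1,1'-binaphthyl-2,2'-diyl hydrogen phosphate] (10 mol %; the antipode that gives the 2R,3S,4S upper unit), 13 (3 equiv), 5 Å MS, CH2Cl2, –20 °C → rt
Reagents that add atoms: none
Why: Proposed new method: the phosphoric acid protonates the carbinol of 9 and, with loss of water, gives the hydrogen-bonded (E)-o-quinone methide 14 from either epimer; the acetoxy-bearing carbon of 13, the nucleophilic terminus of a 4-alkoxystyrene, attacks the methide carbon (C3–C4) and the ring A oxygen collapses on the incipient 4-benzyloxybenzyl cation (O1–C2). The closest known reaction type is the Brønsted-acid-catalysed inverse-demand hetero-Diels–Alder reaction of o-quinone methides with styrenes and β-alkylstyrenes to 2,4-cis-diarylchromans, including chiral phosphoric acid versions, whereas a β-acyloxystyrene has not been used as the 2π partner. Ring C closes as a six-membered dihydropyran in this asynchronous [4+2] cycloaddition (4π O=C8a–C4a=C4 plus 2π C3=C2), not in a separate cyclisation. C2 and C3 become trans because the (E)-geometry of 13 is carried over suprafacially, C4 becomes cis to C2 and trans to C3 because the 4-benzyloxyphenyl group lies endo over the (E)-methide whose ring D substituent points outward, and the absolute sense (2R,3S,4S) is dictated by the chiral phosphate bound to the methide oxygen, which has to override the weak bias of the remote C2' and C3' centres. The step needs regioselectivity (aryl at C2, oxygen at C3), secured because the 4-benzyloxyphenyl group stabilises positive charge at C2 far better than the weakly donating acetoxy group could at C3, and it needs capture of the methide to outrun its self-condensation, for which the excess of 13, the sieves and the low temperature are provided.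

Step 11
Reactants: 15 hexa-O-benzyl 3-O-acetate
Product: 16 hexa-O-benzyl guibourtinidol-(4α→8)-epiafzelechin (free C3 hydroxyl)
Conditions: K2CO3 (0.2 equiv), MeOH/THF, rt
Reagents that add atoms: none
Why: Base-catalysed transesterification (methanolysis) of the secondary acetate, done while every phenol is still benzylated so that no phenolate can epimerise C2 or C2' through a quinone methide.

Step 12
Reactants: 16 hexa-O-benzyl guibourtinidol-(4α→8)-epiafzelechin
Product: 17 guibourtinidol-(4α→8)-epiafzelechin (target)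
Conditions: H2 (1 atm), Pd(OH)2/C, THF/MeOH, rt
Reagents that add atoms: none
Why: Catalytic hydrogenolysis of the six benzyl ethers under neutral conditions, which, as known for benzylated proanthocyanidins, leaves the flavan C2–O bonds, the interflavan C4–C8' bond and all five stereocentres intact.

Compound list
1 | (-)-epiafzelechin, (2R,3R)-2-(4-hydroxyphenyl)chroman-3,5,7-triol | Oc1ccc([C@H]2Oc3cc(O)cc(O)c3C[C@H]2O)cc1 | starting material
2 | 5,7,4'-tri-O-benzylepiafzelechin, (2R,3R)-5,7-bis(benzyloxy)-2-[4-(benzyloxy)phenyl]chroman-3-ol | c1c(OCc2ccccc2)cc(OCc2ccccc2)c2c1O[C@H](c1ccc(OCc3ccccc3)cc1)[C@H](O)C2 | intermediate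
3 | 8-bromo-5,7,4'-tri-O-benzylepiafzelechin | Brc1c(OCc2ccccc2)cc(OCc2ccccc2)c2c1O[C@H](c1ccc(OCc3ccccc3)cc1)[C@H](O)C2 | intermediate
4 | 8-bromo-3,5,7,4'-tetra-O-benzylepiafzelechin | Brc1c(OCc2ccccc2)cc(OCc2ccccc2)c2c1O[C@H](c1ccc(OCc3ccccc3)cc1)[C@H](OCc1ccccc1)C2 | intermediate
5 | 4-(benzyloxy)-2-hydroxybenzaldehyde | O=Cc1ccc(OCc2ccccc2)cc1O | starting material
6 | 2-(allyloxy)-4-(benzyloxy)benzaldehyde | O=Cc1ccc(OCc2ccccc2)cc1OCC=C | intermediate
7 | 8-lithio-3,5,7,4'-tetra-O-benzylepiafzelechin (aryllithium formed in the flask) | [Li]c1c(OCc2ccccc2)cc(OCc2ccccc2)c2c1O[C@H](c1ccc(OCc3ccccc3)cc1)[C@H](OCc1ccccc1)C2 | intermediate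
8 | [2-(allyloxy)-4-(benzyloxy)phenyl][(2R,3R)-3,5,7-tris(benzyloxy)-2-(4-benzyloxyphenyl)chroman-8-yl]methanol (carbinol epimers) | OC(c1ccc(OCc2ccccc2)cc1OCC=C)c1c(OCc2ccccc2)cc(OCc2ccccc2)c2c1O[C@H](c1ccc(OCc3ccccc3)cc1)[C@H](OCc1ccccc1)C2 | intermediate
9 | [4-(benzyloxy)-2-hydroxyphenyl][(2R,3R)-3,5,7-tris(benzyloxy)-2-(4-benzyloxyphenyl)chroman-8-yl]methanol (carbinol epimers) | OC(c1ccc(OCc2ccccc2)cc1O)c1c(OCc2ccccc2)cc(OCc2ccccc2)c2c1O[C@H](c1ccc(OCc3ccccc3)cc1)[C@H](OCc1ccccc1)C2 | intermediate
10 | 4-(benzyloxy)benzaldehyde | O=Cc1ccc(OCc2ccccc2)cc1 | starting material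
11 | (E)-2-[4-(benzyloxy)styryl]-4,4,5,5-tetramethyl-1,3,2-dioxaborolane | CC1(C)OB(/C=C/c2ccc(OCc3ccccc3)cc2)OC1(C)C | intermediate
12 | potassium (E)-[4-(benzyloxy)styryl]trifluoroborate | [K+].F[B-](F)(F)/C=C/c1ccc(OCc2ccccc2)cc1 | intermediate
13 | (E)-4-(benzyloxy)styryl acetate | CC(=O)O/C=C/c1ccc(OCc2ccccc2)cc1 | intermediate
14 | (E)-3-(benzyloxy)-6-{[(2R,3R)-3,5,7-tris(benzyloxy)-2-(4-benzyloxyphenyl)chroman-8-yl]methylidene}cyclohexa-2,4-dien-1-one (ring A o-quinone methide formed in the flask) | O=C1C=C(OCc2ccccc2)C=C/C1=C\c1c(OCc2ccccc2)cc(OCc2ccccc2)c2c1O[C@H](c1ccc(OCc3ccccc3)cc1)[C@H](OCc1ccccc1)C2 | intermediate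
15 | (2R,3S,4S)-7-(benzyloxy)-2-[4-(benzyloxy)phenyl]-4-[(2R,3R)-3,5,7-tris(benzyloxy)-2-(4-benzyloxyphenyl)chroman-8-yl]chroman-3-yl acetate | C(c1ccccc1)Oc1ccc([C@H]2Oc3cc(OCc4ccccc4)ccc3[C@@H](c3c(OCc4ccccc4)cc(OCc4ccccc4)c4c3O[C@H](c3ccc(OCc5ccccc5)cc3)[C@H](OCc3ccccc3)C4)[C@@H]2OC(C)=O)cc1 | intermediate
16 | (2R,3S,4S)-7-(benzyloxy)-2-[4-(benzyloxy)phenyl]-4-[(2R,3R)-3,5,7-tris(benzyloxy)-2-(4-benzyloxyphenyl)chroman-8-yl]chroman-3-ol | C(c1ccccc1)Oc1ccc([C@H]2Oc3cc(OCc4ccccc4)ccc3[C@@H](c3c(OCc4ccccc4)cc(OCc4ccccc4)c4c3O[C@H](c3ccc(OCc5ccccc5)cc3)[C@H](OCc3ccccc3)C4)[C@@H]2O)cc1 | intermediate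
17 | (2R,3S,4S)-2-(4-hydroxyphenyl)-4-[(2R,3R)-3,5,7-trihydroxy-2-(4-hydroxyphenyl)chroman-8-yl]chroman-3,7-diol, guibourtinidol-(4α→8)-epiafzelechin | Oc1ccc([C@H]2Oc3cc(O)ccc3[C@@H](c3c(O)cc(O)c4c3O[C@H](c3ccc(O)cc3)[C@H](O)C4)[C@@H]2O)cc1 | target

Total step count: 12. Longest linear sequence: 8 steps (steps 1, 2, 3, 5, 6, 10, 11, 12, from epiafzelechin).

Steps most likely to fail

Step 10 (proposed new method). The acetoxy-substituted alkene may add too slowly to the strongly stabilised, sterically shielded methide. Self-condensation of the methide through the free C6' position of ring D, hydrolysis of the enol acetate by the water released, addition with the opposite regiochemistry, or weak facial discrimination by the phosphate could then prevail. The fallback uses known chemistry, sets out from 9 and rejoins the route at 16. Commercial 4'-(benzyloxy)acetophenone is converted with TMSOTf/Et3N into 1-[4-(benzyloxy)phenyl]-1-(trimethylsilyloxy)ethene F1, a far stronger π-nucleophile in which oxygen and aryl polarise the alkene in the same direction. Under the same phosphoric acid (whichever enantiomer leads to the 4S adduct) at –40 °C it should undergo the classical o-quinone methide/enol ether cycloaddition with 14 to the 2-(trimethylsilyloxy)-2,4-diarylchroman F2, which is not isolated. Catalytic pyridinium p-toluenesulfonate then removes trimethylsilanol to give the (4S)-2,4-diaryl-4H-chromene F3, with C4 set by the catalyst at a temperature where its control is better. Hydroboration with BH3·THF at 0 °C places boron at C3 on the face opposite the C4 aryl and hydrogen at C2 on the same face, giving the C3 alkylborane F4. Oxidation with NaOH/H2O2, which retains configuration, should give the 2,3-trans-3,4-trans alcohol 16 directly.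

Step 6. The unmasked o-hydroxybenzhydrol may ionise on the adsorbent or on standing, and the methide so formed may condense with itself before it meets the dienophile. The fallback sets out from 8 and comes back at 9, and stores the material at the ketone oxidation level. Oxidation of 8 with MnO2 (CH2Cl2, rt) gives [2-(allyloxy)-4-(benzyloxy)phenyl][(2R,3R)-3,5,7-tris(benzyloxy)-2-(4-benzyloxyphenyl)chroman-8-yl]methanone F5, which cannot ionise. The same Pd(PPh3)4/morpholine deallylation then gives the hydrogen-bonded 2-hydroxybenzophenone [4-(benzyloxy)-2-hydroxyphenyl][(2R,3R)-3,5,7-tris(benzyloxy)-2-(4-benzyloxyphenyl)chroman-8-yl]methanone F6, which can be purified and kept. Reduction with NaBH4 (THF/MeOH, 0 °C) immediately before use, with a basic work-up, returns 9 as a crude solution that goes straight into step 10.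

Step 5. The hindered, doubly ortho-oxygenated aryllithium may add sluggishly to the electron-rich, ortho-alkoxylated aldehyde, so that protonation and benzyl ether rearrangement of the aryllithium outrun C–C bond formation. The fallback sets out from 4 and comes back at 8, with the polarity of the union reversed. The aryllithium 7 is quenched with the small, reactive electrophile DMF to give (2R,3R)-3,5,7-tris(benzyloxy)-2-[4-(benzyloxy)phenyl]chroman-8-carbaldehyde F7. Commercial 3-(benzyloxy)phenol is iodinated ortho to the hydroxyl and para to the ether (I2, NaHCO3, THF/H2O) to 5-(benzyloxy)-2-iodophenol F8, then allylated (allyl bromide, K2CO3, DMF) to 2-(allyloxy)-4-(benzyloxy)-1-iodobenzene F9. Iodine–magnesium exchange (i-PrMgCl·LiCl, THF, –20 °C) converts F9 into the unhindered Grignard reagent [2-(allyloxy)-4-(benzyloxy)phenyl]magnesium chloride F10, whose addition to F7 should give 8.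

Further compounds
F1 | step 10 | 1-[4-(benzyloxy)phenyl]-1-(trimethylsilyloxy)ethene | C=C(O[Si](C)(C)C)c1ccc(OCc2ccccc2)cc1
F2 | step 10 | (4S)-7-(benzyloxy)-2-[4-(benzyloxy)phenyl]-2-(trimethylsilyloxy)-4-[(2R,3R)-3,5,7-tris(benzyloxy)-2-(4-benzyloxyphenyl)chroman-8-yl]chroman (C2 epimers, not isolated) | C(c1ccccc1)Oc1ccc(C2(O[Si](C)(C)C)Oc3cc(OCc4ccccc4)ccc3[C@@H](c3c(OCc4ccccc4)cc(OCc4ccccc4)c4c3O[C@H](c3ccc(OCc5ccccc5)cc3)[C@H](OCc3ccccc3)C4)C2)cc1
F3 | step 10 | (4S)-7-(benzyloxy)-2-[4-(benzyloxy)phenyl]-4-[(2R,3R)-3,5,7-tris(benzyloxy)-2-(4-benzyloxyphenyl)chroman-8-yl]-4H-chromene | C(c1ccccc1)Oc1ccc(C2Oc3cc(OCc4ccccc4)ccc3[C@@H](c3c(OCc4ccccc4)cc(OCc4ccccc4)c4c3O[C@H](c3ccc(OCc5ccccc5)cc3)[C@H](OCc3ccccc3)C4)C=2)cc1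
F4 | step 10 | C3 borane adduct of F3, (2S,3S,4S)-3-boranyl-7-(benzyloxy)-2-[4-(benzyloxy)phenyl]-4-[(2R,3R)-3,5,7-tris(benzyloxy)-2-(4-benzyloxyphenyl)chroman-8-yl]chroman (not isolated) | C(c1ccccc1)Oc1ccc([C@H]2Oc3cc(OCc4ccccc4)ccc3[C@@H](c3c(OCc4ccccc4)cc(OCc4ccccc4)c4c3O[C@H](c3ccc(OCc5ccccc5)cc3)[C@H](OCc3ccccc3)C4)[C@@H]2B)cc1
F5 | step 6 | [2-(allyloxy)-4-(benzyloxy)phenyl][(2R,3R)-3,5,7-tris(benzyloxy)-2-(4-benzyloxyphenyl)chroman-8-yl]methanone | O=C(c1ccc(OCc2ccccc2)cc1OCC=C)c1c(OCc2ccccc2)cc(OCc2ccccc2)c2c1O[C@H](c1ccc(OCc3ccccc3)cc1)[C@H](OCc1ccccc1)C2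
F6 | step 6 | [4-(benzyloxy)-2-hydroxyphenyl][(2R,3R)-3,5,7-tris(benzyloxy)-2-(4-benzyloxyphenyl)chroman-8-yl]methanone | O=C(c1ccc(OCc2ccccc2)cc1O)c1c(OCc2ccccc2)cc(OCc2ccccc2)c2c1O[C@H](c1ccc(OCc3ccccc3)cc1)[C@H](OCc1ccccc1)C2
F7 | step 5 | (2R,3R)-3,5,7-tris(benzyloxy)-2-[4-(benzyloxy)phenyl]chroman-8-carbaldehyde | O=Cc1c(OCc2ccccc2)cc(OCc2ccccc2)c2c1O[C@H](c1ccc(OCc3ccccc3)cc1)[C@H](OCc1ccccc1)C2
F8 | step 5 | 5-(benzyloxy)-2-iodophenol | Oc1cc(OCc2ccccc2)ccc1I
F9 | step 5 | 2-(allyloxy)-4-(benzyloxy)-1-iodobenzene | C=CCOc1cc(OCc2ccccc2)ccc1I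
F10 | step 5 | [2-(allyloxy)-4-(benzyloxy)phenyl]magnesium chloride | C=CCOc1cc(OCc2ccccc2)ccc1[Mg]Cl
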